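You want the part of the solid electrophile in the flask that has reacted by 10 d. Before any model is fitted, the earlier runs give an estimate of that, provided you follow the fraction left and not the fraction made.

all flasks: free base 2.25 M; gas 55 mM (held)
- theta: solid electrophile 0.75 M; run made earlier
- gamma: solid electrophile 1.1 M; run made earlier
- flask: solid electrophile 1.5 M; time 10 d

| run | time / d | solid electrophile / % | target / % |
|---|---|---|---|
| theta | 0.833 | 0 | 16 |
| theta | 2.50 | 2 | 54 |
| theta | 5.00 | 3 | 79 |
| theta | 8.00 | 1 | 96 |
| theta | 10.0 | 0 | 95 |
| gamma | 0.833 | 5 | 16 |
| gamma | 2.50 | 1 | 49 |
| gamma | 5.00 | 2 | 75 |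
| gamma | 8.00 | 0 | 91 |
| gamma | 10.0 | 1 | 94 |

(each reading ± 1.5 percentage points)

1. part of the solid electrophile that has reacted (what has only dissolved counts as not reacted) at 10 d
2. share of the unused nucleophile that is free and not bound as protonated nucleophile, at 10 d

- as a solid, counted per litre of solution: solid electrophile
- at the start none of nucleophile is dissolved
- the numbers in the tables scatter by 1.5 percentage points (one standard deviation)
- candidate steps: solid electrophile <-> electrophile; nucleophile + acid set free <-> protonated nucleophile; acid set free + free base <-> salt of the base; electrophile + nucleophile <-> acid set free + target; gas <-> nucleophile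
- at the start none of the solid electrophile is in solution
- what has only dissolved of solid electrophile counts as not reacted
- the earlier runs do not show how much of nucleophile is bound; that part of a forecast is a guess

The gamma run looks nearly the same as the flask, with 1.1 M of solid electrophile against 1.5 M and the same free base and gas. Theta, at 0.75 M, reads 95% target at 10.0 d and gamma reads 94%, a gap of 1 percentage point, which is less than the scatter of 1.5 points. That one gap does not show that the charge makes no difference, since at 2.50 d theta reads 54% and gamma 49%, so it is a working assumption of mine, and no finding, that the flask will end where gamma ends. My own reckoning takes gamma's last reading: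

κ = −ln(fraction left) / time = 0.281 d⁻¹

left in the flask = exp(−κ × time) = 6.00%

You can call κ the fade constant, the negative logarithm of the fraction left divided by the time, and you should take it as an average over that whole time, not as a rate constant. My reckoning therefore says 94.0% reacted. The forecast differs, with 90% reacted. It also puts 70% of the unused nucleophile free, saying “Most nucleophile should therefore remain free”, and it calls that share a guess.

The flask gives 94.2% reacted and 5.49% free.

    solid electrophile ⇌ electrophile, rate k1*(cs1 - [electrophile]) while solid is left; crystals form when [electrophile] > cs1 (solubility = 0.900 M, k = 1.20 × 10⁻⁴ s⁻¹)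
    nucleophile + acid set free ⇌ protonated nucleophile, settled at all times (K = 3800 L mol⁻¹)
    acid set free + free base ⇌ salt of the base (K = 19000 L mol⁻¹, k = 7.10 × 10⁻⁵ L mol⁻¹ s⁻¹)
    electrophile + nucleophile ⇌ acid set free + target (K = 50.0, k = 7.60 × 10⁻⁵ L mol⁻¹ s⁻¹)
    gas ⇌ nucleophile, rate k5*(csat - [nucleophile]) (kL = 3.30 × 10⁻⁴ s⁻¹)

The flask's own κ is 0.284 d⁻¹, and its free share stands 65 points below the forecast. Now take the neighbouring flask, the same recipe with 0.38 M of solid electrophile. Gamma's κ says 6.00% left there too, but that flask holds 3.2%, solid and dissolved together, at 10 d. Its κ is 0.345 d⁻¹, higher than gamma's, and 19.3% of its unused nucleophile is free.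

The runs are simulated on assumed constants, noise included.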